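**Retrosynthetic overview**
- The C13=C14 butenolide comes from Rh–H isomerisation of an α-alkylidene lactone, itself made by cross-metathesis of a C9-allyl triol with α-methylene-γ-butyrolactone.
- C3-OH, C8-CH2OH and C9-H come from one dissolving-metal reduction (then LiAlH4) of a C3-ketone / C8(ester)=C9(allyl) enoate, reached by Stille allylation of the enol triflate of a ring-B β-keto ester.
- The C4 quaternary centre and the trans ring fusion come from Birch reductive methylation of a 4-(benzyloxymethyl) enone while the β-keto ester rests as its enolate.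
- Ring B with C17 attached comes from a one-carbon ring expansion (ethyl diazoacetate, C7 migrates) of the cyclopentanone of a Hajos–Parrish-type enedione; this is the key step.
- Ring A is made first, by amine-catalysed annulation of 2-methylcyclopentane-1,3-dione with tetrahydropyran-4-one as a latent 5-hydroxypent-1-en-3-one. Ring order: A, five-membered precursor of B, B by expansion, butenolide last.

Assumption: atom labels C1–C20 are labdane numbers (C17 = CH2OH on C8, C18 = CH3 and C19 = CH2OH on C4, C20 = CH3 on C10); catalysts, bases, Lewis acids and the benzyl donor are bought reagents.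

**Route**

Step 1
Reactants: 1 2-methylcyclopentane-1,3-dione; 2 tetrahydro-4H-pyran-4-one
Product: 5 (7aR)-4-(hydroxymethyl)-7a-methyl-2,3,7,7a-tetrahydro-1H-indene-1,5(6H)-dione, via 5-hydroxypent-1-en-3-one 3 (not isolated), via triketone 4 (not isolated)
Conditions: D-phenylalanine (1.0 equiv), (1R)-(−)-10-camphorsulfonic acid (0.5 equiv), 2 (3 equiv), DMF, 70 °C, 48 h, one pot
Reagents that add atoms: none
Why: Proposed new method: the primary amine condenses with 2 to an enamine whose E1cB loss of the ring alkoxide (retro-oxa-Michael) unmasks the vinyl-ketone iminium of 3, dione 1 adds irreversibly (Michael) to give 4, and the phenylalanine enamine of 4 (on the CH2CH2OH side, the only one that can close a six-membered ring) undergoes the Hajos–Parrish–Eder–Sauer–Wiechert aldol condensation, D-Phe setting C10 (C7a) as R; the closest known reactions are the Phe/CSA Hajos–Parrish annulation of ethyl-vinyl-ketone-derived triketones and Robinson annulations that use Mannich bases or β-chloro ketones as latent enones, the new element being a cyclic β-alkoxy ketone as the latent enone so that its oxygen stays as C19-OH.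

Step 2
Reactants: 5 (7aR)-4-(hydroxymethyl)-7a-methyl-2,3,7,7a-tetrahydro-1H-indene-1,5(6H)-dione
Product: 6 (7aR)-4-[(benzyloxy)methyl]-7a-methyl-2,3,7,7a-tetrahydro-1H-indene-1,5(6H)-dione
Conditions: BnOC(=NH)CCl3 (1.3 equiv), TfOH (5 mol%), CH2Cl2/cyclohexane, 0 °C to rt
Reagents that add atoms: benzyl 2,2,2-trichloroacetimidate, N=C(OCc1ccccc1)C(Cl)(Cl)Cl
Why: Acid-catalysed O-benzylation with a trichloroacetimidate avoids base on the enedione; the benzyl ether blocks O–H insertion of the diazo ester in step 3 and is removed without an extra step in step 4.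

Step 3
Reactants: 6 (7aR)-4-[(benzyloxy)methyl]-7a-methyl-2,3,7,7a-tetrahydro-1H-indene-1,5(6H)-dione; 7 ethyl diazoacetate
Product: 8 ethyl (8aR)-5-[(benzyloxy)methyl]-1-hydroxy-8a-methyl-6-oxo-3,4,6,7,8,8a-hexahydronaphthalene-2-carboxylate
Conditions: BF3·OEt2 (1.2 equiv, promoter), 7 (1.5 equiv), CH2Cl2, 0 °C to rt
Reagents that add atoms: none
Why: Lewis-acid-promoted diazoacetate homologation (Tiffeneau–Demjanov-type 1,2-shift): the diazo ester adds to the BF3-activated saturated cyclopentanone (the conjugated enone carbonyl is too weak an electrophile), the less substituted C7 methylene migrates to the diazonium carbon with loss of N2 as in the D-homoannulation of 17-keto steroids, and ring B forms with C17 already on C8 as an enolised β-keto ester; no stereocentre is touched.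

Step 4
Reactants: 8 ethyl (8aR)-5-[(benzyloxy)methyl]-1-hydroxy-8a-methyl-6-oxo-3,4,6,7,8,8a-hexahydronaphthalene-2-carboxylate
Product: 10 ethyl (4aS,5R,8aR)-1-hydroxy-5-(hydroxymethyl)-5,8a-dimethyl-6-oxo-3,4,4a,5,6,7,8,8a-octahydronaphthalene-2-carboxylate, via trilithium enolate 9 (not isolated)
Conditions: LiHMDS (1.05 equiv), THF, −78 °C; then Li (5 equiv), NH3(l)/THF, t-BuOH (2 equiv), −78 °C; isoprene; MeI (1.5 equiv), −78 to −45 °C; NH4Cl
Reagents that add atoms: iodomethane, CI
Why: Birch-type reductive alkylation in which the β-keto ester, held as its lithium enolate, is inert to Li/NH3 and far less nucleophilic than the ketone enolate; the enone is reduced with axial protonation at C5 (trans fusion), the benzyl ether is cleaved to the C19 alkoxide (which cannot β-eliminate), and MeI attacks enolate C4 on the face opposite the angular C10 methyl, so the new CH3 is equatorial (C18) and CH2OH is axial (C19, cis to C20).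

Step 5
Reactants: 10 ethyl (4aS,5R,8aR)-1-hydroxy-5-(hydroxymethyl)-5,8a-dimethyl-6-oxo-3,4,4a,5,6,7,8,8a-octahydronaphthalene-2-carboxylate
Product: 11 ethyl (4aS,5R,8aR)-5-(hydroxymethyl)-5,8a-dimethyl-6-oxo-1-[(trifluoromethanesulfonyl)oxy]-3,4,4a,5,6,7,8,8a-octahydronaphthalene-2-carboxylate
Conditions: KHMDS (1.05 equiv), THF, −78 °C; PhNTf2 (1.1 equiv), −78 to 0 °C; NH4Cl
Reagents that add atoms: N-phenyl-bis(trifluoromethanesulfonimide), O=S(=O)(N(c1ccccc1)S(=O)(=O)C(F)(F)F)C(F)(F)F
Why: Enol triflate formation: one equivalent of base removes only the β-keto ester proton (pKa about 11, far below the alcohol and the C2–H of the ketone), the enolate is O-sulfonylated by PhNTf2, and the cold, base-limited conditions avoid retro-aldol loss of C19.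

Step 6
Reactants: 11 ethyl (4aS,5R,8aR)-5-(hydroxymethyl)-5,8a-dimethyl-6-oxo-1-[(trifluoromethanesulfonyl)oxy]-3,4,4a,5,6,7,8,8a-octahydronaphthalene-2-carboxylate; 12 allyltrimethylstannane
Product: 13 ethyl (4aS,5R,8aR)-5-(hydroxymethyl)-5,8a-dimethyl-6-oxo-1-(prop-2-en-1-yl)-3,4,4a,5,6,7,8,8a-octahydronaphthalene-2-carboxylate
Conditions: Pd(PPh3)4 (5 mol%), LiCl (3 equiv), THF, 65 °C
Reagents that add atoms: none
Why: Stille coupling of a vinyl triflate forms the C9–C11 bond under neutral conditions; the allylstannane does not add to the C3 ketone (an allylzinc or Grignard reagent would) and the β-hydroxy ketone is not exposed to base.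

Step 7
Reactants: 13 ethyl (4aS,5R,8aR)-5-(hydroxymethyl)-5,8a-dimethyl-6-oxo-1-(prop-2-en-1-yl)-3,4,4a,5,6,7,8,8a-octahydronaphthalene-2-carboxylate
Product: 15 ethyl (1R,2S,4aS,5R,6R,8aS)-6-hydroxy-5-(hydroxymethyl)-5,8a-dimethyl-1-(prop-2-en-1-yl)decahydronaphthalene-2-carboxylate, via C8-epimeric ester 14 (not isolated)
Conditions: Li (10 equiv), NH3(l)/THF, t-BuOH (4 equiv), −78 to −33 °C, inverse addition; NH4Cl; then NaOEt (0.3 equiv), EtOH, rt
Reagents that add atoms: none
Why: Dissolving-metal (Birch-type) reduction: the tetrasubstituted enoate is reduced 1,4 with axial protonation of the C9 carbanion on the face opposite C20 (allyl equatorial, H9 anti to C20), the C3 ketone gives the thermodynamically preferred equatorial alcohol, the isolated terminal alkene and the ester enolate survive, and ethoxide equilibration moves the C8 ester from the kinetic epimer 14 to the equatorial, trans-diequatorial 15.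

Step 8
Reactants: 15 ethyl (1R,2S,4aS,5R,6R,8aS)-6-hydroxy-5-(hydroxymethyl)-5,8a-dimethyl-1-(prop-2-en-1-yl)decahydronaphthalene-2-carboxylate
Product: 16 (1R,2S,4aS,5R,6R,8aS)-2,5-bis(hydroxymethyl)-5,8a-dimethyl-1-(prop-2-en-1-yl)decahydronaphthalen-6-ol
Conditions: LiAlH4 (3 equiv), THF, 0 °C to rt; aqueous NaOH work-up
Reagents that add atoms: none
Why: LiAlH4 ester reduction turns the equatorial C8 ester into the C17 CH2OH group without epimerisation; the terminal alkene is inert.

Step 9
Reactants: 16 (1R,2S,4aS,5R,6R,8aS)-2,5-bis(hydroxymethyl)-5,8a-dimethyl-1-(prop-2-en-1-yl)decahydronaphthalen-6-ol; 17 α-methylene-γ-butyrolactone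
Product: 18 (3E)-3-{2-[(1R,2S,4aS,5R,6R,8aS)-6-hydroxy-2,5-bis(hydroxymethyl)-5,8a-dimethyldecahydronaphthalen-1-yl]ethylidene}oxolan-2-one
Conditions: Hoveyda–Grubbs II (5 mol%), 2,6-dichloro-1,4-benzoquinone (10 mol%), 17 (5 equiv), CH2Cl2, 40 °C
Reagents that add atoms: none
Why: Olefin cross-metathesis between a terminal alkene and the 1,1-disubstituted alkene of an α-methylene lactone (a known pairing) forms C12=C13 with loss of ethene; the quinone suppresses Ru–H isomerisation of 17, free hydroxyls are tolerated, and the alkene geometry does not matter because the alkene is moved in step 10.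

Step 10
Reactants: 18 (3E)-3-{2-[(1R,2S,4aS,5R,6R,8aS)-6-hydroxy-2,5-bis(hydroxymethyl)-5,8a-dimethyldecahydronaphthalen-1-yl]ethylidene}oxolan-2-one
Product: 19 3-{2-[(1R,2S,4aS,5R,6R,8aS)-6-hydroxy-2,5-bis(hydroxymethyl)-5,8a-dimethyldecahydronaphthalen-1-yl]ethyl}furan-2(5H)-one
Conditions: RhCl3·3H2O (5 mol%), EtOH, 78 °C
Reagents that add atoms: none
Why: Rh–H addition and β-hydride elimination (alkene isomerisation of α-alkylidene-γ-butyrolactones) moves the exocyclic C12=C13 bond into the ring to give the more stable endocyclic butenolide; C13 becomes sp2, so no stereocentre is at risk.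

**Compound list**

1 | 2-methylcyclopentane-1,3-dione | CC1C(=O)CCC1=O | starting material
2 | tetrahydro-4H-pyran-4-one | O=C1CCOCC1 | starting material
3 | 5-hydroxypent-1-en-3-one (not isolated) | C=CC(=O)CCO | intermediate
4 | 2-(5-hydroxy-3-oxopentyl)-2-methylcyclopentane-1,3-dione (not isolated) | CC1(CCC(=O)CCO)C(=O)CCC1=O | intermediate
5 | (7aR)-4-(hydroxymethyl)-7a-methyl-2,3,7,7a-tetrahydro-1H-indene-1,5(6H)-dione | OCC1=C2CCC(=O)[C@]2(C)CCC1=O | intermediate
6 | (7aR)-4-[(benzyloxy)methyl]-7a-methyl-2,3,7,7a-tetrahydro-1H-indene-1,5(6H)-dione | c1ccccc1COCC1=C2CCC(=O)[C@]2(C)CCC1=O | intermediate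
7 | ethyl diazoacetate | CCOC(=O)C=[N+]=[N-] | starting material
8 | ethyl (8aR)-5-[(benzyloxy)methyl]-1-hydroxy-8a-methyl-6-oxo-3,4,6,7,8,8a-hexahydronaphthalene-2-carboxylate (enol form of the C9-oxo C8-ester) | c1ccccc1COCC1=C2CCC(C(=O)OCC)=C(O)[C@]2(C)CCC1=O | intermediate
9 | trilithium salt of the C19 alkoxide / C3(4) enolate / ring-B β-keto ester enolate, C5-H trans to C10-CH3 (not isolated) | [Li+].[Li+].[Li+].[O-]CC=1[C@H]2CCC(C(=O)OCC)=C([O-])[C@]2(C)CCC=1[O-] | intermediate
10 | ethyl (4aS,5R,8aR)-1-hydroxy-5-(hydroxymethyl)-5,8a-dimethyl-6-oxo-3,4,4a,5,6,7,8,8a-octahydronaphthalene-2-carboxylate | C[C@]1(CO)[C@H]2CCC(C(=O)OCC)=C(O)[C@]2(C)CCC1=O | intermediate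
11 | ethyl (4aS,5R,8aR)-5-(hydroxymethyl)-5,8a-dimethyl-6-oxo-1-[(trifluoromethanesulfonyl)oxy]-3,4,4a,5,6,7,8,8a-octahydronaphthalene-2-carboxylate | C[C@]1(CO)[C@H]2CCC(C(=O)OCC)=C(OS(=O)(=O)C(F)(F)F)[C@]2(C)CCC1=O | intermediate
12 | allyltrimethylstannane | C=CC[Sn](C)(C)C | starting material
13 | ethyl (4aS,5R,8aR)-5-(hydroxymethyl)-5,8a-dimethyl-6-oxo-1-(prop-2-en-1-yl)-3,4,4a,5,6,7,8,8a-octahydronaphthalene-2-carboxylate | C[C@]1(CO)[C@H]2CCC(C(=O)OCC)=C(CC=C)[C@]2(C)CCC1=O | intermediate
14 | ethyl (1R,2R,4aS,5R,6R,8aS)-6-hydroxy-5-(hydroxymethyl)-5,8a-dimethyl-1-(prop-2-en-1-yl)decahydronaphthalene-2-carboxylate (axial ester, not isolated) | C[C@]1(CO)[C@H]2CC[C@@H](C(=O)OCC)[C@@H](CC=C)[C@]2(C)CC[C@H]1O | intermediate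
15 | ethyl (1R,2S,4aS,5R,6R,8aS)-6-hydroxy-5-(hydroxymethyl)-5,8a-dimethyl-1-(prop-2-en-1-yl)decahydronaphthalene-2-carboxylate | C[C@]1(CO)[C@H]2CC[C@H](C(=O)OCC)[C@@H](CC=C)[C@]2(C)CC[C@H]1O | intermediate
16 | (1R,2S,4aS,5R,6R,8aS)-2,5-bis(hydroxymethyl)-5,8a-dimethyl-1-(prop-2-en-1-yl)decahydronaphthalen-6-ol | C[C@]1(CO)[C@H]2CC[C@H](CO)[C@@H](CC=C)[C@]2(C)CC[C@H]1O | intermediate
17 | α-methylene-γ-butyrolactone (3-methylideneoxolan-2-one) | C=C1CCOC1=O | starting material
18 | (3E)-3-{2-[(1R,2S,4aS,5R,6R,8aS)-6-hydroxy-2,5-bis(hydroxymethyl)-5,8a-dimethyldecahydronaphthalen-1-yl]ethylidene}oxolan-2-one | C[C@]1(CO)[C@H]2CC[C@H](CO)[C@@H](C/C=C3\CCOC3=O)[C@]2(C)CC[C@H]1O | intermediate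
19 | 14-deoxy-17-hydroxyandrographolide, 3-{2-[(1R,2S,4aS,5R,6R,8aS)-6-hydroxy-2,5-bis(hydroxymethyl)-5,8a-dimethyldecahydronaphthalen-1-yl]ethyl}furan-2(5H)-one | C[C@]1(CO)[C@H]2CC[C@H](CO)[C@@H](CCC3=CCOC3=O)[C@]2(C)CC[C@H]1O | target

**Step count and risks**

Total step count: 10. Longest linear sequence: 10 steps (1 to 19); 7, 12 and 17 are bought.

The three steps most likely to fail:

Step 1 (the proposed new annulation). The retro-oxa-Michael unmasking of 2 may be too slow, or the free hydroxyl may lower the enantioselectivity. The fallback uses known chemistry, sets out from 1 and comes back at 6, so 5 and step 2 are bypassed. Benzyl alcohol is added to acrolein to give 3-(benzyloxy)propanal F1, vinylmagnesium bromide gives 5-(benzyloxy)pent-1-en-3-ol F2, and Dess–Martin oxidation gives 5-(benzyloxy)pent-1-en-3-one F3. Michael addition of 1 (Et3N, EtOAc) then gives 2-[5-(benzyloxy)-3-oxopentyl]-2-methylcyclopentane-1,3-dione F4, and the established D-phenylalanine/CSA Hajos–Parrish cyclodehydration of this ethyl-ketone-type triketone gives 6.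

Step 4 (reductive methylation beside the β-keto ester enolate). The ring-B enolate may be C- or O-methylated, or partly reduced. The fallback sets out from 8 and comes back at 15. The β-keto ester is masked covalently (TBSOTf, Et3N) as silyl enol ether F5. Only the enone is then reduced with Li (2.2 equiv)/NH3 and the single enolate is trapped with MeI, giving benzyl-retaining methyl ketone F6. CsF/PhNTf2 converts the silyl enol ether into benzyl-protected enol triflate F7, Stille allylation as in step 6 gives benzyl-protected allyl enoate F8, and the step 7 conditions applied to F8 also cleave the benzyl ether and deliver 15.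

Step 10 (exocyclic to endocyclic alkene shift). The isomerisation may stop at an equilibrium mixture or move the alkene toward C11. The fallback sets out from 18 and comes back at 19. Nickel boride conjugate reduction (NaBH4, NiCl2·6H2O, MeOH) gives saturated lactone F9 as a C13 epimer mixture. Deprotonation with excess LDA and PhSeBr gives α-phenylselenyl lactone F10, and selenoxide syn-elimination (H2O2, pyridine) toward the ring C14–H gives 19. Any exocyclic isomer formed in the elimination is 18 and is recycled.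

**Further compounds**

F1 | step 1 | 3-(benzyloxy)propanal | O=CCCOCc1ccccc1
F2 | step 1 | 5-(benzyloxy)pent-1-en-3-ol (racemic) | C=CC(O)CCOCc1ccccc1
F3 | step 1 | 5-(benzyloxy)pent-1-en-3-one | C=CC(=O)CCOCc1ccccc1
F4 | step 1 | 2-[5-(benzyloxy)-3-oxopentyl]-2-methylcyclopentane-1,3-dione | CC1(CCC(=O)CCOCc2ccccc2)C(=O)CCC1=O
F5 | step 4 | ethyl (8aR)-5-[(benzyloxy)methyl]-1-[(tert-butyldimethylsilyl)oxy]-8a-methyl-6-oxo-3,4,6,7,8,8a-hexahydronaphthalene-2-carboxylate | c1ccccc1COCC1=C2CCC(C(=O)OCC)=C(O[Si](C)(C)C(C)(C)C)[C@]2(C)CCC1=O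
F6 | step 4 | ethyl (4aS,5R,8aR)-5-[(benzyloxy)methyl]-1-[(tert-butyldimethylsilyl)oxy]-5,8a-dimethyl-6-oxo-3,4,4a,5,6,7,8,8a-octahydronaphthalene-2-carboxylate | C[C@]1(COCc3ccccc3)[C@H]2CCC(C(=O)OCC)=C(O[Si](C)(C)C(C)(C)C)[C@]2(C)CCC1=O
F7 | step 4 | ethyl (4aS,5R,8aR)-5-[(benzyloxy)methyl]-5,8a-dimethyl-6-oxo-1-[(trifluoromethanesulfonyl)oxy]-3,4,4a,5,6,7,8,8a-octahydronaphthalene-2-carboxylate | C[C@]1(COCc3ccccc3)[C@H]2CCC(C(=O)OCC)=C(OS(=O)(=O)C(F)(F)F)[C@]2(C)CCC1=O
F8 | step 4 | ethyl (4aS,5R,8aR)-5-[(benzyloxy)methyl]-5,8a-dimethyl-6-oxo-1-(prop-2-en-1-yl)-3,4,4a,5,6,7,8,8a-octahydronaphthalene-2-carboxylate | C[C@]1(COCc3ccccc3)[C@H]2CCC(C(=O)OCC)=C(CC=C)[C@]2(C)CCC1=O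
F9 | step 10 | 3-{2-[(1R,2S,4aS,5R,6R,8aS)-6-hydroxy-2,5-bis(hydroxymethyl)-5,8a-dimethyldecahydronaphthalen-1-yl]ethyl}oxolan-2-one (C13 epimer mixture) | C[C@]1(CO)[C@H]2CC[C@H](CO)[C@@H](CCC3CCOC3=O)[C@]2(C)CC[C@H]1O
F10 | step 10 | 3-{2-[(1R,2S,4aS,5R,6R,8aS)-6-hydroxy-2,5-bis(hydroxymethyl)-5,8a-dimethyldecahydronaphthalen-1-yl]ethyl}-3-(phenylselanyl)oxolan-2-one (C13 epimer mixture) | C[C@]1(CO)[C@H]2CC[C@H](CO)[C@@H](CCC3([Se]c4ccccc4)CCOC3=O)[C@]2(C)CC[C@H]1O
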